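**Strategy.** Ring C is cut at C3–C4 and O1–C2. This exploits the salicyloyl pattern of ring A, where O1 on C8a sits ortho to the C4 carbonyl carbon on C4a, so that ring A arrives as a salicylaldehyde and C2–C3 as an aryl alkyne. In one pot, chelation-assisted rhodium hydroacylation joins the aldehyde carbon to C3, and a cinchona thiourea then adds the phenol oxygen to C2 with control of configuration. The alkyne carries an allyl ester on the future C3: it fixes the regiochemistry, activates the enone for the asymmetric closure, and leaves afterwards by palladium-catalysed decarboxylation. Precursors and cyclised product are isomers.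

Key step: step 5

Assumption: the thiourea derived from 9-amino-9-deoxy-epi-quinidine is taken to deliver the 2S series in step 5; should the sense of induction prove opposite, the quinine-derived pseudoenantiomer is used under the same conditions.

**Step 1**
Reactants: 1 2,4-dihydroxybenzaldehyde
Product: 2 2,4-dihydroxy-3-(3-methylbut-2-en-1-yl)benzaldehyde
Conditions: prenyl bromide, KOH, H2O, 0 °C → rt; chromatography
Reagents that add atoms: 1-bromo-3-methylbut-2-ene (prenyl bromide), CC(C)=CCBr
Why: In water the phenoxide of 1 is alkylated at carbon by the allylic bromide (phenoxide C-alkylation), and C3 between the two oxygens is the most nucleophilic ring position, so 2 should be the main C-prenylated product, separable from O- and C5-alkylated material, though only modest efficiency is expected.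

**Step 2**
Reactants: 3 2,2-dimethyl-2H-chromene-6-carbonitrile
Product: 4 2,2-dimethyl-2H-chromene-6-carbaldehyde
Conditions: i-Bu2AlH (DIBAL-H), toluene, −78 °C; then aq. potassium sodium tartrate (KNaC4H4O6), rt
Reagents that add atoms: water, O
Why: Partial reduction of a nitrile: DIBAL-H adds once to give an N-aluminio imine that is stable in the cold and is hydrolysed to the aldehyde on work-up, while the chromene alkene and ether are inert to the hydride.

**Step 3**
Reactants: 4 2,2-dimethyl-2H-chromene-6-carbaldehyde
Product: 5 6-ethynyl-2,2-dimethyl-2H-chromene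
Conditions: dimethyl (1-diazo-2-oxopropyl)phosphonate, K2CO3, MeOH, 0 °C → rt
Reagents that add atoms: dimethyl (1-diazo-2-oxopropyl)phosphonate (Ohira–Bestmann reagent), CC(=O)C(=[N+]=[N-])P(=O)(OC)OC
Why: Seyferth–Gilbert homologation in the Ohira–Bestmann version: the diazophosphonate anion released by methanolysis adds to the non-enolisable aldehyde, dimethyl phosphate and nitrogen are lost, and the alkylidene carbene rearranges to the terminal alkyne under conditions mild enough for the chromene.

**Step 4**
Reactants: 5 6-ethynyl-2,2-dimethyl-2H-chromene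
Product: 6 prop-2-en-1-yl 3-(2,2-dimethyl-2H-chromen-6-yl)prop-2-ynoate
Conditions: n-BuLi, THF, −78 °C; then added to allyl chloroformate, THF, −78 °C
Reagents that add atoms: allyl chloroformate (prop-2-en-1-yl carbonochloridate), C=CCOC(Cl)=O
Why: Deprotonation of the terminal alkyne and C-acylation of the lithium acetylide by the chloroformate should give the ynoate, with inverse addition to excess electrophile suppressing a second acetylide addition.

**Step 5**
Reactants: 2 2,4-dihydroxy-3-(3-methylbut-2-en-1-yl)benzaldehyde; 6 prop-2-en-1-yl 3-(2,2-dimethyl-2H-chromen-6-yl)prop-2-ynoate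
Product: 8 prop-2-en-1-yl (2S,3R)-2-(2,2-dimethyl-2H-chromen-6-yl)-7-hydroxy-8-(3-methylbut-2-en-1-yl)-4-oxo-3,4-dihydro-2H-chromene-3-carboxylate, via Z-alkylidene keto ester 7 (not isolated)
Conditions: [Rh(cod)OMe]2 (2.5 mol %), 1,1'-bis(diphenylphosphino)ferrocene (dppf, 5 mol %), toluene, 60 °C; then −25 °C, 9-amino-9-deoxy-epi-quinidine 3,5-bis(trifluoromethyl)phenyl thiourea (10 mol %)
Reagents that add atoms: none
Why: The monovalent rhodium phenoxide formed at the 2-OH of 2 directs oxidative addition of the aldehyde C–H bond to a five-membered trivalent acyl rhodium hydride chelate, syn hydrometalation of ynoate 6 puts hydride on the aryl-bearing carbon and rhodium on the ester-bearing carbon, and C–C reductive elimination forms C3–C4 in enone 7; after cooling, the thiourea binds the keto ester by double hydrogen bonding while its quinuclidine nitrogen activates the 2-OH, which adds to the benzylidene carbon to form O1–C2. The closest known reactions are the tandem rhodium-catalysed salicylaldehyde–alkyne hydroacylation/oxa-Michael route to chroman-4-ones and the cinchona-thiourea cyclisation of 2-hydroxyaryl alkylidene keto esters to flavanones, merged here in one flask. Ring C closes by a 6-endo-trig intramolecular oxa-Michael addition. C2 is set by the chiral catalyst, which exposes one face of the alkylidene in the hydrogen-bonded complex, whereas C3 is epimerisable, should settle trans to the aryl group and is erased in step 6. The step needs acyl delivery to the carbon next to the ester, which the polarisation of the ynoate and the aryl group both favour, and reaction at the alkyne in preference to the prenyl, chromene and allyl alkenes, which insert far more slowly into the chelated hydride. It also needs the absence of racemic ring closure during the rhodium stage, which is why the methoxide-bridged precatalyst is used without added inorganic base.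

**Step 6**
Reactants: 8 prop-2-en-1-yl (2S,3R)-2-(2,2-dimethyl-2H-chromen-6-yl)-7-hydroxy-8-(3-methylbut-2-en-1-yl)-4-oxo-3,4-dihydro-2H-chromene-3-carboxylate (used directly after filtration through a short silica pad)
Product: 10 (2S)-2-(2,2-dimethyl-2H-chromen-6-yl)-7-hydroxy-8-(3-methylbut-2-en-1-yl)-2,3-dihydro-4H-chromen-4-one, via keto acid 9 (not isolated)
Conditions: Pd(PPh3)4 (5 mol %), HCO2H, Et3N, THF, 0 °C → rt
Reagents that add atoms: none
Why: Tsuji deallylation–decarboxylation: zerovalent palladium ionises the allyl ester, formate reduces the allyl palladium unit to propene, and keto acid 9 loses CO2 at room temperature through its enol, which removes the C3 substituent under buffered conditions that should leave the C2 stereocentre, the prenyl group and the chromene untouched.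

**Compound list**
1 | 2,4-dihydroxybenzaldehyde | O=Cc1ccc(O)cc1O | starting material
2 | 2,4-dihydroxy-3-(3-methylbut-2-en-1-yl)benzaldehyde | CC(C)=CCc1c(O)ccc(C=O)c1O | intermediate
3 | 2,2-dimethyl-2H-chromene-6-carbonitrile | CC1(C)C=Cc2cc(C#N)ccc2O1 | starting material
4 | 2,2-dimethyl-2H-chromene-6-carbaldehyde | CC1(C)C=Cc2cc(C=O)ccc2O1 | intermediate
5 | 6-ethynyl-2,2-dimethyl-2H-chromene | CC1(C)C=Cc2cc(C#C)ccc2O1 | intermediate
6 | prop-2-en-1-yl 3-(2,2-dimethyl-2H-chromen-6-yl)prop-2-ynoate | C=CCOC(=O)C#Cc1ccc2OC(C)(C)C=Cc2c1 | intermediate
7 | prop-2-en-1-yl (2Z)-2-[2,4-dihydroxy-3-(3-methylbut-2-en-1-yl)benzoyl]-3-(2,2-dimethyl-2H-chromen-6-yl)prop-2-enoate (not isolated) | C=CCOC(=O)/C(=C\c1ccc2OC(C)(C)C=Cc2c1)C(=O)c1ccc(O)c(CC=C(C)C)c1O | intermediate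
8 | prop-2-en-1-yl (2S,3R)-2-(2,2-dimethyl-2H-chromen-6-yl)-7-hydroxy-8-(3-methylbut-2-en-1-yl)-4-oxo-3,4-dihydro-2H-chromene-3-carboxylate (trans; C3 labile) | CC(C)=CCc1c(O)ccc2c1O[C@H](c1ccc3c(c1)C=CC(C)(C)O3)[C@@H](C(=O)OCC=C)C2=O | intermediate
9 | (2S,3R)-2-(2,2-dimethyl-2H-chromen-6-yl)-7-hydroxy-8-(3-methylbut-2-en-1-yl)-4-oxo-3,4-dihydro-2H-chromene-3-carboxylic acid (not isolated) | CC(C)=CCc1c(O)ccc2c1O[C@H](c1ccc3c(c1)C=CC(C)(C)O3)[C@@H](C(=O)O)C2=O | intermediate
10 | (2S)-2-(2,2-dimethyl-2H-chromen-6-yl)-7-hydroxy-8-(3-methylbut-2-en-1-yl)-2,3-dihydro-4H-chromen-4-one | CC(C)=CCc1c(O)ccc2c1O[C@H](c1ccc3c(c1)C=CC(C)(C)O3)CC2=O | target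

**Total step count:** 6
**Longest linear sequence:** 5 steps (3 → 4 → 5 → 6 → 8 → 10)

**Steps most likely to fail**

1. Step 5. Hydrometalation may run in the wrong sense, or the phenol may add to the ynoate before C–H activation. The free 4-OH may slow either catalyst. Ring closure may also begin before the chiral catalyst is present, which would lower the enantiomeric purity.

2. Step 1. Site selectivity of the phenoxide alkylation may be poor (O- against C-alkylation, C5 against C3, double alkylation). The fallback sets out from 1 and comes back at 2. The non-chelated 4-OH of 1 is alkylated with 3-chloro-3-methylbut-1-yne (K2CO3, KI, catalytic CuI, acetone, reflux) to 2-hydroxy-4-[(2-methylbut-3-yn-2-yl)oxy]benzaldehyde F1. Semi-hydrogenation (H2, Pd on CaCO3 poisoned with Pb(OAc)2, quinoline, EtOAc) gives 2-hydroxy-4-[(2-methylbut-3-en-2-yl)oxy]benzaldehyde F2. Heating in N,N-diethylaniline at about 130 °C then brings about an aromatic Claisen rearrangement to C3, the position favoured by the bond fixation of the chelated salicylaldehyde, and delivers 2.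

3. Step 6. Ring C may open reversibly (retro-oxa-Michael through the C3 enol) before or during loss of CO2, with partial loss of the C2 configuration. The fallback sets out from 10 of insufficient enantiomeric purity and comes back at 10. Ring C is opened on purpose with aqueous KOH in EtOH, followed by quick acidification, to (2E)-1-[2,4-dihydroxy-3-(3-methylbut-2-en-1-yl)phenyl]-3-(2,2-dimethyl-2H-chromen-6-yl)prop-2-en-1-one F3. A chalcone isomerase (chalcone–flavanone isomerase, an intramolecular lyase; a type 2 enzyme from a legume, which accepts chalcones lacking the 6'-hydroxyl) in phosphate buffer at pH 7.5 with DMSO as co-solvent should then reclose the ring to the 2S flavanone under enzyme control. Acceptance of this prenylated substrate would have to be screened.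

**Further compounds**
F1 | step 1 | 2-hydroxy-4-[(2-methylbut-3-yn-2-yl)oxy]benzaldehyde | C#CC(C)(C)Oc1ccc(C=O)c(O)c1
F2 | step 1 | 2-hydroxy-4-[(2-methylbut-3-en-2-yl)oxy]benzaldehyde | C=CC(C)(C)Oc1ccc(C=O)c(O)c1
F3 | step 6 | (2E)-1-[2,4-dihydroxy-3-(3-methylbut-2-en-1-yl)phenyl]-3-(2,2-dimethyl-2H-chromen-6-yl)prop-2-en-1-one | CC(C)=CCc1c(O)ccc(C(=O)/C=C/c2ccc3OC(C)(C)C=Cc3c2)c1O
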